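**Plan**

1. Notation: tetralin locants are used throughout, also for open-chain precursors (C1 aryl, C2 CO2Me, C3 CH2OH, C4, C4a, C5–C8, C8a). Ring A is the benzo ring, ring B the saturated ring, and Ar = 4-(benzyloxy)-3-methoxyphenyl.
2. Enabling feature: ring A carries only OMe on C6 and OH on C7, with C5 and C8 as CH. C8a=C8–C7(OSi)=C6(OMe) can therefore be an open 1-methoxy-2-silyloxydiene and C4a≡C5H a terminal alkyne, held together by the C1–C4 chain.
3. Retrosynthesis: remove the three protecting groups; cut C4a–C8a and C5–C6 together (diene–yne (4+2), then dehydrogenation), which opens rings B and A at once; cut C6–C7 (methoxymethyl anion onto an enal); cut C1–C2 (Ireland–Claisen of an allyl ester) to an allylic alcohol and a hexynoic acid.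
4. Forward: the alcohol (four steps from O-benzylvanillin) and the acid (five steps from mono-tert-butyl succinate) are esterified. The Claisen step joins the chain, which is then taken to the methoxy enone and its silyl dienol ether. Rings B and A close in one operation, and two deprotections finish.
5. Stereochemistry: C3 comes from an Evans alkylation; the carbinol of the allylic alcohol from asymmetric transfer hydrogenation; C1 and C2 from that carbinol by chirality transfer through the chair Claisen transition state of the (E)-silyl ketene acetal. The ring-forming step makes no lasting stereocentre.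

Key step: step 16

Assumption: tributyl(methoxymethyl)stannane is taken as a purchasable reagent, and the hydroxy ester target is taken not to lactonise under neutral hydrogenolysis.

**Route**

Step 1
Reactants: 1 4-(benzyloxy)-3-methoxybenzaldehyde
Product: 2 1-(benzyloxy)-4-ethynyl-2-methoxybenzene
Conditions: dimethyl (1-diazo-2-oxopropyl)phosphonate, K2CO3, MeOH, 0 °C → rt
Reagents that add atoms: dimethyl (1-diazo-2-oxopropyl)phosphonate, CC(=O)C(=[N+]=[N-])P(=O)(OC)OC
Why: Seyferth–Gilbert homologation in its Ohira–Bestmann form: methanolysis of the acetyl group frees the diazomethylphosphonate anion, which olefinates the non-enolisable aryl aldehyde and, after loss of dinitrogen and a 1,2-hydrogen shift, should give the terminal alkyne without touching the benzyl ether.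

Step 2
Reactants: 2 1-(benzyloxy)-4-ethynyl-2-methoxybenzene; 3 methyl 2,2-dimethoxyacetate
Product: 5 4-Ar-1,1-dimethoxybut-3-yn-2-one, via lithium acetylide 4 (not isolated)
Conditions: nBuLi, THF, −78 °C; cannulated into 3 (2 equiv), THF, −78 °C; AcOH quench at −78 °C
Reagents that add atoms: none
Why: acylation of an alkynyllithium by an activated ester: the two α-methoxy groups stabilise the lithium-chelated tetrahedral adduct until the cold quench (the behaviour that makes dialkoxyacetates act like Weinreb amides), so a single addition to the ynone is expected.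

Step 3
Reactants: 5 4-Ar-1,1-dimethoxybut-3-yn-2-one
Product: 6 (2R)-4-Ar-1,1-dimethoxybut-3-yn-2-ol
Conditions: Ru[(S,S)-TsNCH(Ph)CH(Ph)NH](p-cymene) (1 mol %), iPrOH, rt
Reagents that add atoms: none
Why: Noyori asymmetric transfer hydrogenation of an alkynyl ketone: the ruthenium hydride–amine pair delivers H to the carbonyl face that places the alkyne where the aryl group of an aryl ketone sits, which with the (S,S) ligand should set the carbinol as (R) (R because the acetal carbon outranks the alkyne), and the base-free catalyst spares the ynone.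

Step 4
Reactants: 6 (2R)-4-Ar-1,1-dimethoxybut-3-yn-2-ol
Product: 7 (2R,3E)-4-Ar-1,1-dimethoxybut-3-en-2-ol
Conditions: NaAlH2(OCH2CH2OMe)2, THF, 0 °C → rt; aq. potassium sodium tartrate
Reagents that add atoms: none
Why: hydroxyl-directed trans-hydroalumination of a propargylic alcohol followed by protonolysis of the vinylalanate should give only the (E)-allylic alcohol and leaves the carbinol centre and the acetal unchanged.

Step 5
Reactants: 8 4-(tert-butoxy)-4-oxobutanoic acid; 9 (4S)-4-benzyl-1,3-oxazolidin-2-one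
Product: 11 tert-butyl 4-[(4S)-4-benzyl-2-oxo-1,3-oxazolidin-3-yl]-4-oxobutanoate, via mixed pivalic anhydride 10 (not isolated)
Conditions: PivCl, Et3N, THF, −20 °C; then 9, LiCl, rt
Reagents that add atoms: none
Why: N-acylation of an oxazolidinone through a mixed anhydride: the hindered pivaloyl carbonyl steers the lithium-chloride-activated oxazolidinone to the succinyl carbonyl, a standard entry to Evans imides that a tert-butyl ester tolerates.

Step 6
Reactants: 11 tert-butyl 4-[(4S)-4-benzyl-2-oxo-1,3-oxazolidin-3-yl]-4-oxobutanoate; 12 3-bromo-1-(trimethylsilyl)prop-1-yne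
Product: 14 tert-butyl (3S)-3-{[(4S)-4-benzyl-2-oxo-1,3-oxazolidin-3-yl]carbonyl}-6-(trimethylsilyl)hex-5-ynoate, via sodium enolate 13 (not isolated)
Conditions: NaN(SiMe3)2, THF, −78 °C; then 12, −78 → −40 °C
Reagents that add atoms: none
Why: Evans asymmetric alkylation: the imide α-hydrogens are far more acidic than those beside the tert-butyl ester, the chelated (Z)-enolate is shielded on one face by the benzyl group of the (4S) auxiliary, and the silyl-capped propargylic bromide (the cap blocks allenyl attack) should enter from the open face to set the (S) centre that becomes C3.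

Step 7
Reactants: 14 tert-butyl (3S)-3-{[(4S)-4-benzyl-2-oxo-1,3-oxazolidin-3-yl]carbonyl}-6-(trimethylsilyl)hex-5-ynoate
Product: 15 tert-butyl (3S)-3-(hydroxymethyl)-6-(trimethylsilyl)hex-5-ynoate
Conditions: LiBH4, MeOH (1 equiv), Et2O, 0 °C
Reagents that add atoms: none
Why: reductive removal of the Evans auxiliary: lithium borohydride reduces the activated exocyclic imide carbonyl to the primary alcohol and releases the oxazolidinone, while the tert-butyl ester and the alkynylsilane are not reduced and the stereocentre is kept.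

Step 8
Reactants: 15 tert-butyl (3S)-3-(hydroxymethyl)-6-(trimethylsilyl)hex-5-ynoate
Product: 16 tert-butyl (3S)-3-[(benzyloxy)methyl]-6-(trimethylsilyl)hex-5-ynoate
Conditions: 2-(benzyloxy)-1-methylpyridinium triflate, MgO, PhCF3, 85 °C
Reagents that add atoms: 2-(benzyloxy)-1-methylpyridinium trifluoromethanesulfonate, C[n+]1ccccc1OCc1ccccc1.[O-]S(=O)(=O)C(F)(F)F
Why: O-benzylation under neutral conditions by thermal benzyl transfer from a 2-benzyloxypyridinium salt (acid scavenged by MgO), chosen because an alkoxide (Williamson conditions) would close the γ-lactone onto the ester and attack the C–Si bond.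

Step 9
Reactants: 16 tert-butyl (3S)-3-[(benzyloxy)methyl]-6-(trimethylsilyl)hex-5-ynoate
Product: 17 (3S)-3-[(benzyloxy)methyl]-6-(trimethylsilyl)hex-5-ynoic acid
Conditions: CF3CO2H, CH2Cl2, 0 °C → rt
Reagents that add atoms: none
Why: acidolysis of a tert-butyl ester (loss of 2-methylpropene through the tert-butyl cation) should free the acid while the benzyl ether and the alkynylsilane, both stable to brief contact with this acid, remain.

Step 10
Reactants: 17 (3S)-3-[(benzyloxy)methyl]-6-(trimethylsilyl)hex-5-ynoic acid; 7 (2R,3E)-4-Ar-1,1-dimethoxybut-3-en-2-ol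
Product: 18 (2R,3E)-4-Ar-1,1-dimethoxybut-3-en-2-yl (3S)-3-[(benzyloxy)methyl]-6-(trimethylsilyl)hex-5-ynoate
Conditions: DCC, DMAP (cat.), CH2Cl2, 0 °C → rt
Reagents that add atoms: none
Why: Steglich esterification: the O-acylisourea is relayed through the acylpyridinium ion to the secondary allylic alcohol under neutral conditions, so neither the acetal nor either stereocentre is at risk.

Step 11
Reactants: 18 (2R,3E)-4-Ar-1,1-dimethoxybut-3-en-2-yl (3S)-3-[(benzyloxy)methyl]-6-(trimethylsilyl)hex-5-ynoate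
Product: 21 (2S,3S)-2-[(1R,2E)-1-Ar-4,4-dimethoxybut-2-en-1-yl]-3-[(benzyloxy)methyl]-6-(trimethylsilyl)hex-5-ynoic acid, via silyl ketene acetal 19 (not isolated), via trimethylsilyl ester 20 (not isolated)
Conditions: LiN(iPr)2, Me3SiCl/Et3N, THF, −78 °C; then rt → 60 °C; pH 5 aqueous work-up
Reagents that add atoms: none
Why: Ireland–Claisen rearrangement: kinetic deprotonation in THF without polar additive should give the ketene acetal with the C3 side chain trans to OSiMe3, and its [3,3] shift through a chair with the dimethoxymethyl group equatorial on the (R) carbinol carbon forms the C1–C2 bond on the face from which oxygen leaves, which sets C1 as (R), makes the new alkene (E) and, through the ketene acetal geometry, places C2 (S) anti to the aryl group, with C3 a spectator and the silyl cap keeping the alkyne C–H away from the base.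

Step 12
Reactants: 21 (2S,3S)-2-[(1R,2E)-1-Ar-4,4-dimethoxybut-2-en-1-yl]-3-[(benzyloxy)methyl]-6-(trimethylsilyl)hex-5-ynoic acid
Product: 23 methyl (2S,3S)-2-[(1R,2E)-1-Ar-4-oxobut-2-en-1-yl]-3-[(benzyloxy)methyl]-6-(trimethylsilyl)hex-5-ynoate, via methyl ester acetal 22 (not isolated)
Conditions: Me3SiCHN2, PhMe/MeOH, 0 °C; concentrate; then PPTS, acetone/H2O, 40 °C
Reagents that add atoms: (trimethylsilyl)diazomethane, C[Si](C)(C)C=[N+]=[N-]; water, O
Why: O-methylation of the acid by the diazoalkane in methanol, then acid-catalysed hydrolysis of the now allylic dimethyl acetal through its conjugated oxocarbenium ion should give the (E)-enal, the weak pyridinium acid being too mild to enolise toward C1 or to cleave C–Si, benzyl ether or ester.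

Step 13
Reactants: 23 methyl (2S,3S)-2-[(1R,2E)-1-Ar-4-oxobut-2-en-1-yl]-3-[(benzyloxy)methyl]-6-(trimethylsilyl)hex-5-ynoate; 24 tributyl(methoxymethyl)stannane
Product: 26 methyl (2S,3S)-2-[(1R,2E,4RS)-1-Ar-4-hydroxy-5-methoxypent-2-en-1-yl]-3-[(benzyloxy)methyl]hex-5-ynoate, via silyl-capped alcohol 25 (not isolated)
Conditions: 24, nBuLi, THF, −78 °C; CeCl3, −78 °C; then 23, −78 °C; aq. NH4Cl work-up; crude, K2CO3, MeOH, rt
Reagents that add atoms: none
Why: tin–lithium exchange gives the methoxymethyl carbanion, whose organocerium form should add 1,2 to the aldehyde faster than it attacks the ester or removes the C1 hydrogen (C6 is thereby attached to C7), and carbonate-catalysed methanolysis of the C(sp)–Si bond then frees the alkyne; the new carbinol forms as both epimers, which is of no consequence because step 14 oxidises it.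

Step 14
Reactants: 26 methyl (2S,3S)-2-[(1R,2E,4RS)-1-Ar-4-hydroxy-5-methoxypent-2-en-1-yl]-3-[(benzyloxy)methyl]hex-5-ynoate
Product: 27 methyl (2S,3S)-2-[(1R,2E)-1-Ar-5-methoxy-4-oxopent-2-en-1-yl]-3-[(benzyloxy)methyl]hex-5-ynoate
Conditions: Dess–Martin periodinane, pyridine, CH2Cl2, 0 °C → rt
Reagents that add atoms: none
Why: Dess–Martin oxidation of the allylic alcohol (ligand exchange at hypervalent iodine, then removal of the carbinol hydrogen) should give the (E)-enone under buffered conditions that do not epimerise C1 or C2, and it erases the uncontrolled carbinol centre.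

Step 15
Reactants: 27 methyl (2S,3S)-2-[(1R,2E)-1-Ar-5-methoxy-4-oxopent-2-en-1-yl]-3-[(benzyloxy)methyl]hex-5-ynoate
Product: 29 methyl (2S,3S)-2-{(1R,2E,4Z)-1-Ar-4-[(tert-butyldimethylsilyl)oxy]-5-methoxypenta-2,4-dien-1-yl}-3-[(benzyloxy)methyl]hex-5-ynoate, via lithium enolate 28 (not isolated)
Conditions: LiN(SiMe3)2, THF, −78 °C; then tBuMe2SiOTf, −78 °C; Et3N, pentane, aq. NaHCO3; used at once
Reagents that add atoms: tert-butyldimethylsilyl trifluoromethanesulfonate, CC(C)(C)[Si](C)(C)OS(=O)(=O)C(F)(F)F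
Why: kinetic enolisation and O-silylation: the bulky lithium amide at −78 °C should take a proton from the unhindered, methoxy-acidified C6 methylene rather than from the hindered tertiary C1–H, lithium held between the enolate oxygen and OMe gives the (Z)-enolate, and the silyl triflate traps it on oxygen as the cross-conjugated dienol ether whose OMe points away from the diene.

Step 16
Reactants: 29 methyl (2S,3S)-2-{(1R,2E,4Z)-1-Ar-4-[(tert-butyldimethylsilyl)oxy]-5-methoxypenta-2,4-dien-1-yl}-3-[(benzyloxy)methyl]hex-5-ynoate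
Product: 31 methyl (1R,2S,3S)-1-Ar-3-[(benzyloxy)methyl]-7-[(tert-butyldimethylsilyl)oxy]-6-methoxy-1,2,3,4-tetrahydronaphthalene-2-carboxylate, via cyclohexadiene 30 (not isolated)
Conditions: [RhCl(C8H14)2]2 (5 mol %), P[OCH(CF3)2]3 (20 mol %), THF (0.02 M), 60 °C; then 0 °C, 2,6-di-tert-butylpyridine, DDQ (1.1 equiv)
Reagents that add atoms: none
Why: The neutral chlororhodium catalyst, made π-acidic by the fluorinated phosphite, binds the alkyne and the near diene double bond, couples C4a with C8a oxidatively to a rhodacycle whose C8–C7–C6 allyl arm then joins C6 to C5 by reductive elimination, so the net change is a suprafacial (4+2) addition giving 1,4-cyclohexadiene 30; DDQ then takes hydride from the doubly allylic C6–H or C8a–H and the cation loses the other proton to give the arene. The closest known reaction type is the transition-metal-catalysed intramolecular diene–alkyne (4+2) cycloisomerisation, followed by quinone dehydrogenation of a 1,4-cyclohexadiene. Ring B closes as a six-membered carbocycle when the four-atom tether C1–C4 brings C8a onto C4a, and ring A closes in the same event as the six-membered ring made of the four diene carbons and the two alkyne carbons. No lasting stereocentre is made: C6 and C8a are stereogenic only in 30 (their hydrogens cis, from suprafacial addition to the outward-methoxy diene) and are erased on aromatisation, while C1, C2 and C3 take no part. The oxygen pattern (OSi on C7, OMe on C6) is fixed by the tether and the chain connectivity, the (E) C8a=C8 bond from step 11 and the outward OMe from step 15 let the s-cis diene reach the alkyne, and loss of hydrogen rather than methanol is secured by a catalyst free of Lewis and protic acid, a hindered-base buffer and a cold DDQ stage in which hydride abstraction from the doubly allylic carbons outruns ionisation of the C6–OMe bond.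

Step 17
Reactants: 31 methyl (1R,2S,3S)-1-Ar-3-[(benzyloxy)methyl]-7-[(tert-butyldimethylsilyl)oxy]-6-methoxy-1,2,3,4-tetrahydronaphthalene-2-carboxylate
Product: 32 methyl (1R,2S,3S)-1-Ar-3-[(benzyloxy)methyl]-7-hydroxy-6-methoxy-1,2,3,4-tetrahydronaphthalene-2-carboxylate
Conditions: Bu4NF, AcOH (1:1), THF, 0 °C
Reagents that add atoms: none
Why: fluoride-induced cleavage of the aryl silyl ether (driven by Si–F bond formation), buffered with acetic acid so that no phenoxide is present to epimerise C2, with the benzyl ethers and the ester unaffected.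

Step 18
Reactants: 32 methyl (1R,2S,3S)-1-Ar-3-[(benzyloxy)methyl]-7-hydroxy-6-methoxy-1,2,3,4-tetrahydronaphthalene-2-carboxylate
Product: 33 methyl (1R,2S,3S)-7-hydroxy-1-(4-hydroxy-3-methoxyphenyl)-3-(hydroxymethyl)-6-methoxy-1,2,3,4-tetrahydronaphthalene-2-carboxylate
Conditions: H2 (1 atm), Pd/C (10 wt % Pd), EtOAc, rt
Reagents that add atoms: none
Why: hydrogenolysis of both benzyl ethers on palladium in a neutral solvent should free the phenol and the primary alcohol without acid or base that could close the γ-lactone between the C3 hydroxymethyl group and the C2 ester, and it leaves the arenes, the ester and the three stereocentres untouched.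

**Compound list**

1 | 4-(benzyloxy)-3-methoxybenzaldehyde (O-benzylvanillin) | O=Cc1ccc(OCc2ccccc2)c(OC)c1 | starting material
2 | 1-(benzyloxy)-4-ethynyl-2-methoxybenzene | C#Cc1ccc(OCc2ccccc2)c(OC)c1 | intermediate
3 | methyl 2,2-dimethoxyacetate | COC(=O)C(OC)OC | starting material
4 | lithium [4-(benzyloxy)-3-methoxyphenyl]acetylide | [Li]C#Cc1ccc(OCc2ccccc2)c(OC)c1 | intermediate
5 | 4-[4-(benzyloxy)-3-methoxyphenyl]-1,1-dimethoxybut-3-yn-2-one | COC(OC)C(=O)C#Cc1ccc(OCc2ccccc2)c(OC)c1 | intermediate
6 | (2R)-4-[4-(benzyloxy)-3-methoxyphenyl]-1,1-dimethoxybut-3-yn-2-ol | COC(OC)[C@H](O)C#Cc1ccc(OCc2ccccc2)c(OC)c1 | intermediate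
7 | (2R,3E)-4-[4-(benzyloxy)-3-methoxyphenyl]-1,1-dimethoxybut-3-en-2-ol | COC(OC)[C@H](O)/C=C/c1ccc(OCc2ccccc2)c(OC)c1 | intermediate
8 | 4-(tert-butoxy)-4-oxobutanoic acid (mono-tert-butyl succinate) | CC(C)(C)OC(=O)CCC(=O)O | starting material
9 | (4S)-4-benzyl-1,3-oxazolidin-2-one | O=C1N[C@@H](Cc2ccccc2)CO1 | starting material
10 | 4-(tert-butoxy)-4-oxobutanoic pivalic anhydride | CC(C)(C)OC(=O)CCC(=O)OC(=O)C(C)(C)C | intermediate
11 | tert-butyl 4-[(4S)-4-benzyl-2-oxo-1,3-oxazolidin-3-yl]-4-oxobutanoate | CC(C)(C)OC(=O)CCC(=O)N1[C@@H](Cc2ccccc2)COC1=O | intermediate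
12 | 3-bromo-1-(trimethylsilyl)prop-1-yne | C[Si](C)(C)C#CCBr | starting material
13 | sodium (Z)-enolate of 11 (O–Na and the CH2CO2tBu group cis) | [Na+].[O-]/C(=C\CC(=O)OC(C)(C)C)N1[C@@H](Cc2ccccc2)COC1=O | intermediate
14 | tert-butyl (3S)-3-{[(4S)-4-benzyl-2-oxo-1,3-oxazolidin-3-yl]carbonyl}-6-(trimethylsilyl)hex-5-ynoate | CC(C)(C)OC(=O)C[C@H](CC#C[Si](C)(C)C)C(=O)N1[C@@H](Cc2ccccc2)COC1=O | intermediate
15 | tert-butyl (3S)-3-(hydroxymethyl)-6-(trimethylsilyl)hex-5-ynoate | CC(C)(C)OC(=O)C[C@H](CC#C[Si](C)(C)C)CO | intermediate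
16 | tert-butyl (3S)-3-[(benzyloxy)methyl]-6-(trimethylsilyl)hex-5-ynoate | CC(C)(C)OC(=O)C[C@H](CC#C[Si](C)(C)C)COCc1ccccc1 | intermediate
17 | (3S)-3-[(benzyloxy)methyl]-6-(trimethylsilyl)hex-5-ynoic acid | OC(=O)C[C@H](CC#C[Si](C)(C)C)COCc1ccccc1 | intermediate
18 | (2R,3E)-4-[4-(benzyloxy)-3-methoxyphenyl]-1,1-dimethoxybut-3-en-2-yl (3S)-3-[(benzyloxy)methyl]-6-(trimethylsilyl)hex-5-ynoate | COC(OC)[C@H](OC(=O)C[C@H](CC#C[Si](C)(C)C)COCc1ccccc1)/C=C/c1ccc(OCc2ccccc2)c(OC)c1 | intermediate
19 | (E)-O-trimethylsilyl ketene acetal of 18 (C3 side chain trans to OSiMe3; carbinol R, C3 S) | C[Si](C)(C)O/C(O[C@@H](C(OC)OC)/C=C/c1ccc(OCc2ccccc2)c(OC)c1)=C/[C@H](CC#C[Si](C)(C)C)COCc1ccccc1 | intermediate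
20 | trimethylsilyl (2S,3S)-2-{(1R,2E)-1-[4-(benzyloxy)-3-methoxyphenyl]-4,4-dimethoxybut-2-en-1-yl}-3-[(benzyloxy)methyl]-6-(trimethylsilyl)hex-5-ynoate | C[Si](C)(C)OC(=O)[C@@H]([C@@H](/C=C/C(OC)OC)c1ccc(OCc2ccccc2)c(OC)c1)[C@@H](COCc1ccccc1)CC#C[Si](C)(C)C | intermediate
21 | (2S,3S)-2-{(1R,2E)-1-[4-(benzyloxy)-3-methoxyphenyl]-4,4-dimethoxybut-2-en-1-yl}-3-[(benzyloxy)methyl]-6-(trimethylsilyl)hex-5-ynoic acid | OC(=O)[C@@H]([C@@H](/C=C/C(OC)OC)c1ccc(OCc2ccccc2)c(OC)c1)[C@@H](COCc1ccccc1)CC#C[Si](C)(C)C | intermediate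
22 | methyl (2S,3S)-2-{(1R,2E)-1-[4-(benzyloxy)-3-methoxyphenyl]-4,4-dimethoxybut-2-en-1-yl}-3-[(benzyloxy)methyl]-6-(trimethylsilyl)hex-5-ynoate | COC(=O)[C@@H]([C@@H](/C=C/C(OC)OC)c1ccc(OCc2ccccc2)c(OC)c1)[C@@H](COCc1ccccc1)CC#C[Si](C)(C)C | intermediate
23 | methyl (2S,3S)-2-{(1R,2E)-1-[4-(benzyloxy)-3-methoxyphenyl]-4-oxobut-2-en-1-yl}-3-[(benzyloxy)methyl]-6-(trimethylsilyl)hex-5-ynoate | COC(=O)[C@@H]([C@@H](/C=C/C=O)c1ccc(OCc2ccccc2)c(OC)c1)[C@@H](COCc1ccccc1)CC#C[Si](C)(C)C | intermediate
24 | tributyl(methoxymethyl)stannane | CCCC[Sn](CCCC)(CCCC)COC | starting material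
25 | methyl (2S,3S)-2-{(1R,2E,4RS)-1-[4-(benzyloxy)-3-methoxyphenyl]-4-hydroxy-5-methoxypent-2-en-1-yl}-3-[(benzyloxy)methyl]-6-(trimethylsilyl)hex-5-ynoate (both carbinol epimers) | COC(=O)[C@@H]([C@@H](/C=C/C(O)COC)c1ccc(OCc2ccccc2)c(OC)c1)[C@@H](COCc1ccccc1)CC#C[Si](C)(C)C | intermediate
26 | methyl (2S,3S)-2-{(1R,2E,4RS)-1-[4-(benzyloxy)-3-methoxyphenyl]-4-hydroxy-5-methoxypent-2-en-1-yl}-3-[(benzyloxy)methyl]hex-5-ynoate (both carbinol epimers) | COC(=O)[C@@H]([C@@H](/C=C/C(O)COC)c1ccc(OCc2ccccc2)c(OC)c1)[C@@H](COCc1ccccc1)CC#C | intermediate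
27 | methyl (2S,3S)-2-{(1R,2E)-1-[4-(benzyloxy)-3-methoxyphenyl]-5-methoxy-4-oxopent-2-en-1-yl}-3-[(benzyloxy)methyl]hex-5-ynoate | COC(=O)[C@@H]([C@@H](/C=C/C(=O)COC)c1ccc(OCc2ccccc2)c(OC)c1)[C@@H](COCc1ccccc1)CC#C | intermediate
28 | lithium (Z)-enolate of 27 (O–Li and OMe cis on C7=C6) | COC(=O)[C@@H]([C@@H](/C=C/C(O[Li])=C/OC)c1ccc(OCc2ccccc2)c(OC)c1)[C@@H](COCc1ccccc1)CC#C | intermediate
29 | methyl (2S,3S)-2-{(1R,2E,4Z)-1-[4-(benzyloxy)-3-methoxyphenyl]-4-[(tert-butyldimethylsilyl)oxy]-5-methoxypenta-2,4-dien-1-yl}-3-[(benzyloxy)methyl]hex-5-ynoate | COC(=O)[C@@H]([C@@H](/C=C/C(O[Si](C)(C)C(C)(C)C)=C/OC)c1ccc(OCc2ccccc2)c(OC)c1)[C@@H](COCc1ccccc1)CC#C | intermediate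
30 | methyl (1R,2S,3S)-1-[4-(benzyloxy)-3-methoxyphenyl]-3-[(benzyloxy)methyl]-7-[(tert-butyldimethylsilyl)oxy]-6-methoxy-1,2,3,4,6,8a-hexahydronaphthalene-2-carboxylate (6-H and 8a-H cis; C6 and C8a not assigned, both ring-fusion epimers converge) | COC(=O)[C@@H]1[C@@H](COCc2ccccc2)CC2=CC(OC)C(O[Si](C)(C)C(C)(C)C)=CC2[C@H]1c1ccc(OCc2ccccc2)c(OC)c1 | intermediate
31 | methyl (1R,2S,3S)-1-[4-(benzyloxy)-3-methoxyphenyl]-3-[(benzyloxy)methyl]-7-[(tert-butyldimethylsilyl)oxy]-6-methoxy-1,2,3,4-tetrahydronaphthalene-2-carboxylate | COC(=O)[C@@H]1[C@@H](COCc3ccccc3)Cc2cc(OC)c(O[Si](C)(C)C(C)(C)C)cc2[C@H]1c1ccc(OCc2ccccc2)c(OC)c1 | intermediate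
32 | methyl (1R,2S,3S)-1-[4-(benzyloxy)-3-methoxyphenyl]-3-[(benzyloxy)methyl]-7-hydroxy-6-methoxy-1,2,3,4-tetrahydronaphthalene-2-carboxylate | COC(=O)[C@@H]1[C@@H](COCc3ccccc3)Cc2cc(OC)c(O)cc2[C@H]1c1ccc(OCc2ccccc2)c(OC)c1 | intermediate
33 | methyl (1R,2S,3S)-7-hydroxy-1-(4-hydroxy-3-methoxyphenyl)-3-(hydroxymethyl)-6-methoxy-1,2,3,4-tetrahydronaphthalene-2-carboxylate | COC(=O)[C@@H]1[C@@H](CO)Cc2cc(OC)c(O)cc2[C@H]1c1ccc(O)c(OC)c1 | target

**Step count**

Total: 18 steps. Longest linear sequence: 14 steps (steps 5–18, from 8); the branch from 1 is 13 steps (steps 1–4 and 10–18).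

**Steps most likely to fail, in this order: step 16, step 15, step 2**

Step 16. What may go wrong: the rhodium catalyst may fail to engage the doubly oxygenated diene so that no ring closure takes place, the free alkyne C–H may be drawn into oligomerisation at the metal, or methanol may be lost from the cyclohexadiene in place of hydrogen during aromatisation. The fallback keeps the disconnection but changes the substrate and the metal: a silicon-capped alkyne, zerovalent nickel, and a traceless silyl group on C5. It sets out from 25, obtained by leaving out the carbonate–methanol stage of step 13. Dess–Martin oxidation gives the silyl-capped methoxy enone F1. LiN(SiMe3)2 and then tBuMe2SiOTf at −78 °C give, through its lithium enolate F2, the silyl-capped dienol ether F3. Ni(C8H12)2 with P[OCH(CF3)2]3 in THF at room temperature should then give the 5-silyl cyclohexadiene F4; this zerovalent nickel–phosphite cycloaddition of dienes with silyl alkynes is known to accept silyloxydienes and four-atom tethers. DDQ dehydrogenates F4 to the 5-trimethylsilyl tetralin F5, and ipso-protodesilylation with CF3CO2H in CH2Cl2 at 0 °C (C5 lies ortho to the methoxy group) comes back to the route at 31.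

Step 15. What may go wrong: proton removal at the benzylic γ-position C1 in competition with the methoxymethyl carbon, which would scramble C1 and lead to the linear dienol ether, or hydrolysis of the dienol ether during isolation. The fallback uses no diene at all and makes the same two ring bonds one after the other by carbonyl chemistry. It sets out from 27. Ruthenium-catalysed anti-Markovnikov hydration of the terminal alkyne (CpRuCl(Ph2PCH2PPh2), aqueous 2-propanol, 100 °C) gives the keto aldehyde F6. Pyrrolidine with acetic acid forms the aldehyde enamine, whose C4a adds to C8a of the enone (intramolecular Michael addition, ring B) to give the ring B keto aldehyde F7. On warming, the C6 methylene condenses with the C5 aldehyde (intramolecular aldol condensation, ring A) to give the bicyclic 6-methoxy enone F8. DDQ in dioxane removes the C4a and C8a hydrogens and the dienone tautomerises to the phenol, which is 32. The route is rejoined at 32, and steps 16 and 17 are not needed.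

Step 2. What may go wrong: early collapse of the tetrahedral adduct followed by a second addition of the acetylide to the ynone, or conjugate attack on the product. The fallback replaces ester acylation by addition to an aldehyde and oxidation. It sets out from 2, used as its acetylide 4: addition to 2,2-dimethoxyacetaldehyde in THF at −78 °C gives the racemic propargylic alcohol F9, and MnO2 in CH2Cl2 oxidises it to 5, where the route is rejoined.

**Further compounds**

F1 | step 16 | silyl-capped methoxy enone, methyl (2S,3S)-2-{(1R,2E)-1-[4-(benzyloxy)-3-methoxyphenyl]-5-methoxy-4-oxopent-2-en-1-yl}-3-[(benzyloxy)methyl]-6-(trimethylsilyl)hex-5-ynoate | COC(=O)[C@@H]([C@@H](/C=C/C(=O)COC)c1ccc(OCc2ccccc2)c(OC)c1)[C@@H](COCc1ccccc1)CC#C[Si](C)(C)C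
F2 | step 16 | lithium (Z)-enolate of F1 | COC(=O)[C@@H]([C@@H](/C=C/C(O[Li])=C/OC)c1ccc(OCc2ccccc2)c(OC)c1)[C@@H](COCc1ccccc1)CC#C[Si](C)(C)C
F3 | step 16 | silyl-capped dienol ether, methyl (2S,3S)-2-{(1R,2E,4Z)-1-[4-(benzyloxy)-3-methoxyphenyl]-4-[(tert-butyldimethylsilyl)oxy]-5-methoxypenta-2,4-dien-1-yl}-3-[(benzyloxy)methyl]-6-(trimethylsilyl)hex-5-ynoate | COC(=O)[C@@H]([C@@H](/C=C/C(O[Si](C)(C)C(C)(C)C)=C/OC)c1ccc(OCc2ccccc2)c(OC)c1)[C@@H](COCc1ccccc1)CC#C[Si](C)(C)C
F4 | step 16 | 5-silyl cyclohexadiene, the 5-(trimethylsilyl) analogue of 30 (C6 and C8a not assigned) | COC(=O)[C@@H]1[C@@H](COCc2ccccc2)CC2=C([Si](C)(C)C)C(OC)C(O[Si](C)(C)C(C)(C)C)=CC2[C@H]1c1ccc(OCc2ccccc2)c(OC)c1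
F5 | step 16 | 5-trimethylsilyl tetralin, methyl (1R,2S,3S)-1-[4-(benzyloxy)-3-methoxyphenyl]-3-[(benzyloxy)methyl]-7-[(tert-butyldimethylsilyl)oxy]-6-methoxy-5-(trimethylsilyl)-1,2,3,4-tetrahydronaphthalene-2-carboxylate | COC(=O)[C@@H]1[C@@H](COCc3ccccc3)Cc2c([Si](C)(C)C)c(OC)c(O[Si](C)(C)C(C)(C)C)cc2[C@H]1c1ccc(OCc2ccccc2)c(OC)c1
F6 | step 15 | keto aldehyde, methyl (2S,3S)-2-{(1R,2E)-1-[4-(benzyloxy)-3-methoxyphenyl]-5-methoxy-4-oxopent-2-en-1-yl}-3-[(benzyloxy)methyl]-6-oxohexanoate | COC(=O)[C@@H]([C@@H](/C=C/C(=O)COC)c1ccc(OCc2ccccc2)c(OC)c1)[C@@H](COCc1ccccc1)CCC=O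
F7 | step 15 | ring B keto aldehyde: cyclohexane with C1 aryl, C2 CO2Me and C3 CH2OBn as in 27, CHO on C4a and CH2C(=O)CH2OMe on C8a (C4a and C8a not assigned) | COC(=O)[C@@H]1[C@@H](COCc2ccccc2)CC(C=O)C(CC(=O)COC)[C@H]1c1ccc(OCc2ccccc2)c(OC)c1
F8 | step 15 | bicyclic 6-methoxy enone: 6-methoxy-7-oxo-1,2,3,4,4a,7,8,8a-octahydronaphthalene with C1, C2 and C3 as in 27 (C4a and C8a not assigned) | COC(=O)[C@@H]1[C@@H](COCc2ccccc2)CC2C=C(OC)C(=O)CC2[C@H]1c1ccc(OCc2ccccc2)c(OC)c1
F9 | step 2 | racemic propargylic alcohol, 4-[4-(benzyloxy)-3-methoxyphenyl]-1,1-dimethoxybut-3-yn-2-ol | COC(OC)C(O)C#Cc1ccc(OCc2ccccc2)c(OC)c1
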